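The ten-membered ring is cut at C5–C6. Both atoms are enol-type carbons: C5 lies α to the C4 oxygen function and C6 is the γ-carbon of the C7=C11–C12 butenolide ring, so the bond is made by oxidative coupling of two silyl enol derivatives. Anodic oxidation of an open-chain precursor, in which a C4=C5 enediol bis(silyl) ether is joined through the C1–C2 cis-epoxide and the C10 methylene to a 2-silyloxyfuran, should in one operation form C5–C6, close the carbocycle, set C5 and C6, and release the C4 ketone and the butenolide.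

Key step: step 18

Remark on numbering: C1–C10 are the ring carbons, C11 and C12 the α-carbon and carbonyl of the lactone, C13 the oxymethyl carbon on C11, C14 the methylene carbon on C10 and C15 the methyl carbon on C4; these numbers are used for all intermediates. TBS = tert-butyldimethylsilyl, TBDPS = tert-butyldiphenylsilyl, TES = triethylsilyl, PMB = 4-methoxybenzyl.

Remark on the design of the precursor: the C4=C5 enol ether is made from a C5 aldehyde that can enolise in one direction only. O4 carries the labile TES group that is to be lost and O5 the robust TBS group that is to stay. O13 is carried as a silyl ether and acetylated late, because an acetate there would be an allylic leaving group on the silyloxyfuran and would not survive the organometallic and basic steps.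

Assumption: the sense of induction of the chiral boron reagent (step 6) and of the hydroxyl-directed epoxidation (step 13) is taken from the usual chair-like transition-state models; if a first run showed the opposite sense, the mirror-image controller or the other glycidol enantiomer would be used. The (Z) geometry drawn for 23 is the expected major isomer.

**Route**

Step 1
Reactants: 1 furan-3-ylmethanol
Product: 2 tert-butyl(furan-3-ylmethoxy)dimethylsilane
Conditions: TBSCl, imidazole, CH2Cl2, rt
Reagents that add atoms: tert-butyldimethylsilyl chloride, CC(C)(C)[Si](C)(C)Cl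
Why: Routine silyl ether formation on a primary alcohol.

Step 2
Reactants: 2 tert-butyl(furan-3-ylmethoxy)dimethylsilane
Product: 4 [2-(tert-butyldimethylsilyl)furan-3-yl]methanol, via 2-lithiofuran 3 (not isolated)
Conditions: n-BuLi, HMPA, THF, −78 °C → rt; H2O
Reagents that add atoms: none
Why: Lithiation of the furan α-position next to the oxymethyl group is followed by 1,4 O→C silyl migration (retro-Brook rearrangement), which puts silicon on the carbon that will become C12 and frees the C13 hydroxyl.

Step 3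
Reactants: 4 [2-(tert-butyldimethylsilyl)furan-3-yl]methanol
Product: 6 5-(tert-butyldimethylsilyl)-4-(hydroxymethyl)furan-3-carbaldehyde, via dilithio species 5 (not isolated)
Conditions: n-BuLi (2.2 equiv), DME, 0 °C; DMF, −78 → 0 °C; H2O
Reagents that add atoms: N,N-dimethylformamide, CN(C)C=O
Why: The lithium alkoxide directs the second lithiation to the adjacent β-position (directed ortho-metalation), the neighbouring α-position being blocked by silicon, and formylation introduces C8.

Step 4
Reactants: 6 5-(tert-butyldimethylsilyl)-4-(hydroxymethyl)furan-3-carbaldehyde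
Product: 7 5-(tert-butyldimethylsilyl)-4-{[(tert-butyldiphenylsilyl)oxy]methyl}furan-3-carbaldehyde
Conditions: TBDPSCl, imidazole, DMF, rt
Reagents that add atoms: tert-butyldiphenylsilyl chloride, CC(C)(C)[Si](Cl)(c1ccccc1)c1ccccc1
Why: Routine silylation; the bulky diphenylsilyl ether is chosen to outlast the later selective desilylations.

Step 5
Reactants: 8 2,3-dibromoprop-1-ene
Product: 9 (2-bromoprop-2-en-1-yl)tributylstannane
Conditions: Bu3SnCl, Zn, THF/aq. NH4Cl, rt
Reagents that add atoms: tributyltin chloride, CCCC[Sn](Cl)(CCCC)CCCC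
Why: Barbier-type stannylation in which zinc inserts only into the allylic C–Br bond and the allylzinc is trapped by the tin chloride (either allyl terminus gives the same product), the vinylic bromide being inert.

Step 6
Reactants: 7 5-(tert-butyldimethylsilyl)-4-{[(tert-butyldiphenylsilyl)oxy]methyl}furan-3-carbaldehyde; 9 (2-bromoprop-2-en-1-yl)tributylstannane
Product: 10 (1S)-3-bromo-1-[5-(tert-butyldimethylsilyl)-4-{[(tert-butyldiphenylsilyl)oxy]methyl}furan-3-yl]but-3-en-1-ol
Conditions: (S,S)-1,2-diphenyl-N,N′-bis(p-tolylsulfonyl)ethane-1,2-diamine, BBr3, CH2Cl2, 0 °C → rt, evaporate; 9, CH2Cl2, rt; 7, −78 °C; pH 7 buffer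
Reagents that add atoms: none
Why: Enantioselective allylboration: tin-to-boron exchange gives a chiral 2-bromoallyl diazaborolidine that should add to the Si face of the aldehyde through a chair-like six-membered transition state and set C8 as S under reagent control.

Step 7
Reactants: 10 (1S)-3-bromo-1-[5-(tert-butyldimethylsilyl)-4-{[(tert-butyldiphenylsilyl)oxy]methyl}furan-3-yl]but-3-en-1-ol
Product: 11 tert-butyldiphenylsilyl ether of 10 at the C8 oxygen
Conditions: TBDPSCl, imidazole, DMAP (cat.), DMF, 40 °C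
Reagents that add atoms: tert-butyldiphenylsilyl chloride, CC(C)(C)[Si](Cl)(c1ccccc1)c1ccccc1
Why: Routine silylation of the secondary carbinol, with no change at C8.

Step 8
Reactants: 11 tert-butyldiphenylsilyl ether of 10 at the C8 oxygen
Product: 13 4-[(1S)-3-bromo-1-(tert-butyldiphenylsilyloxy)but-3-en-1-yl]-3-{[(tert-butyldiphenylsilyl)oxy]methyl}furan-2(5H)-one, via silyloxyfuran 12 (not isolated)
Conditions: CH3CO3H, NaOAc, CH2Cl2, 0 °C → rt; then Et3N (cat.)
Reagents that add atoms: peracetic acid, CC(=O)OO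
Why: Peracid oxidation of a 2-silylfuran: epoxidation at the silicon-bearing double bond and 1,2-shift of silicon to oxygen give the silyloxyfuran, which is protonated to the conjugated butenolide, so that silicon fixes C12 as the carbonyl carbon and C6 as the CH2 group.

Step 9
Reactants: 14 (S)-glycidol
Product: 15 (R)-2-{[(4-methoxybenzyl)oxy]methyl}oxirane
Conditions: NaH, PMBCl, Bu4NI (cat.), DMF, 0 °C
Reagents that add atoms: 4-methoxybenzyl chloride, COc1ccc(CCl)cc1
Why: Williamson ether synthesis that leaves the stereocentre untouched (the descriptor changes only through the priority rules).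

Step 10
Reactants: 15 (R)-2-{[(4-methoxybenzyl)oxy]methyl}oxirane
Product: 16 (2R)-1-[(4-methoxybenzyl)oxy]pent-4-yn-2-ol
Conditions: LiC≡CH·H2NCH2CH2NH2, DMSO, rt
Reagents that add atoms: lithium acetylide (ethylenediamine complex), [Li]C#C
Why: SN2 opening of the epoxide by acetylide at the unsubstituted carbon delivers C1–C2 as an alkyne and keeps the future C4 carbinol centre as R.

Step 11
Reactants: 13 4-[(1S)-3-bromo-1-(tert-butyldiphenylsilyloxy)but-3-en-1-yl]-3-{[(tert-butyldiphenylsilyl)oxy]methyl}furan-2(5H)-one; 16 (2R)-1-[(4-methoxybenzyl)oxy]pent-4-yn-2-ol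
Product: 17 enyne PMBO–C5H2–(4R)-C4H(OH)–C3H2–C2≡C1–C10(=C14H2)–C9H2–(8S)-C8H(OTBDPS)–[C7 of 3-(TBDPSOCH2)furan-2(5H)-one]
Conditions: Pd(PPh3)4 (cat.), CuI (cat.), i-Pr2NH, THF, rt → 40 °C
Reagents that add atoms: none
Why: Sonogashira coupling of the vinylic bromide with the terminal alkyne forms the C1–C10 bond without touching the stereocentres.

Step 12
Reactants: 17 enyne
Product: 18 (1Z)-diene: as 17 with a (Z)-C1=C2 double bond
Conditions: Zn(Cu/Ag), MeOH/H2O, rt
Reagents that add atoms: none
Why: Activated-zinc reduction of a conjugated enyne adds hydrogen syn and stops at the (Z)-alkene, leaving the isolated and the electron-poor double bonds alone.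

Step 13
Reactants: 18 (1Z)-diene
Product: 19 epoxy alcohol: as 18 with a (1R,2S)-cis-epoxide in place of C1=C2; (4R)-OH, (8S)
Conditions: VO(acac)2 (cat.), t-BuOOH, CH2Cl2, 0 °C → rt
Reagents that add atoms: tert-butyl hydroperoxide, CC(C)(C)OO
Why: Hydroxyl-directed vanadium-catalysed epoxidation: the vanadate ester of the C4 alcohol delivers oxygen only to the nearby C1=C2 bond through a chair-like transition state with the C5 substituent equatorial, which should give the 1,3-syn epoxy alcohol, that is the (1R,2S)-cis-epoxide.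

Step 14
Reactants: 19 epoxy alcohol
Product: 20 C4 triethylsilyl ether of 19
Conditions: TESCl, imidazole, CH2Cl2, 0 °C
Reagents that add atoms: chlorotriethylsilane, CC[Si](Cl)(CC)CC
Why: Routine silylation that installs on O4 the labile silyl group meant to leave in the key step.

Step 15
Reactants: 20 C4 triethylsilyl ether of 19
Product: 21 C5 primary alcohol: as 20 with OH in place of OPMB
Conditions: DDQ, CH2Cl2/pH 7 buffer, 0 °C
Reagents that add atoms: none
Why: Oxidative cleavage of the p-methoxybenzyl ether (hydride abstraction and hydrolysis of the oxocarbenium ion), to which silyl ethers, epoxide and the unactivated alkenes are inert.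

Step 16
Reactants: 21 C5 primary alcohol
Product: 22 C5 aldehyde: OHC5–(4R)-C4H(OTES)–C3H2–[(2S,1R)-epoxide]–C10(=C14H2)–C9H2–(8S)-C8H(OTBDPS)–butenolide
Conditions: Dess–Martin periodinane, NaHCO3, CH2Cl2, 0 °C → rt
Reagents that add atoms: none
Why: Dess–Martin oxidation is neutral and stops at the aldehyde, so the epoxide and the silyl ethers should survive.

Step 17
Reactants: 22 C5 aldehyde
Product: 23 key precursor: (4Z)-TBSO–C5H=C4(OTES)–C3H2–[(2S,1R)-epoxide]–C10(=C14H2)–C9H2–(8S)-C8H(OTBDPS)–[C7 of 2-(TBSO)-3-(TBDPSOCH2)furan]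
Conditions: TBSOTf, Et3N, CH2Cl2, −78 → 0 °C
Reagents that add atoms: tert-butyldimethylsilyl trifluoromethanesulfonate, CC(C)(C)[Si](C)(C)OS(=O)(=O)C(F)(F)F
Why: Soft enolisation with silyl triflate and amine: the aldehyde has a single α-hydrogen (on C4), so only the C4=C5 enediol ether can form, and the butenolide is converted into its 2-silyloxyfuran in the same operation.

Step 18
Reactants: 23 key precursor
Product: 24 ten-membered keto butenolide: (1R,2S)-1,2-epoxide, C4 ketone, (5S)-OTBS, (6S)-6,12-lactone with C7=C11, (8S)-OTBDPS, C10=C14 methylene, 13-OTBDPS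
Conditions: carbon (RVC) anode, Pt cathode, undivided cell, constant current, 2.2 F/mol; LiClO4 (0.1 M), 2,6-lutidine, i-PrOH, CH2Cl2/MeCN, 1 mM, rt
Reagents that add atoms: none
Why: Proposed new method: the C4=C5 enediol bis(silyl) ether, the most easily oxidised group, should lose one electron at the anode to a radical cation (or, after loss of the labile TES group from O4, the C5 α-keto radical), which is attacked at C5 by C6 of the tethered 2-silyloxyfuran, and a second electron transfer with loss of the furan silyl group then leaves the C4 ketone and the C7=C11 butenolide; the closest known reaction types are the anodic coupling of silyl enol ethers with furans and the oxidative cross-coupling of two silyl enol ethers to 1,4-dicarbonyl compounds. The ten-membered carbocycle closes by bond formation between the terminal sp2 carbons C5 and C6 (endo with respect to both π-systems) at high dilution, with the cis-epoxide, the sp2 C10 and the flat furan bending the chain so that the ends can meet. C6 should be set by the C8 stereocentre, whose bulky silyloxy group is held out of the furan plane by allylic strain and shields one face, and C5 by the enol ether geometry and the C1–C2 epoxide acting through the cyclic transition state; this relay is not established. The step needs ring closure in preference to coupling between molecules and C–C bonding at C5 and C6 only, which the tether, the unsubstituted C5 terminus, the single free α-position (C6) of the furan and the robust silyl group on O5 (so that only O4 is desilylated) are meant to secure.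

Step 19
Reactants: 24 ten-membered keto butenolide
Product: 25 α-hydroxy ketone: as 24 with (5S)-OH
Conditions: HF·pyridine, pyridine, THF, 0 °C → rt
Reagents that add atoms: none
Why: Buffered fluoride cleaves the tert-butyldimethylsilyl ether much faster than the two tert-butyldiphenylsilyl ethers and leaves the epoxide alone.

Step 20
Reactants: 25 α-hydroxy ketone
Product: 26 diol: (4R)-C4(OH)(CH3), (5S)-OH, otherwise as 25
Conditions: MeTi(OiPr)3 (3 equiv), THF, −40 → 0 °C
Reagents that add atoms: methyltitanium triisopropoxide, C[Ti](OC(C)C)(OC(C)C)OC(C)C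
Why: Chelation-controlled 1,2-addition: alcoholysis binds titanium to O5, the five-membered chelate with the C4 carbonyl exposes the face anti to C6 (Cram chelate model) and methyl transfer should give the (4R) tertiary alcohol, while the non-basic reagent spares lactone, epoxide and silyl ethers.

Step 21
Reactants: 26 diol
Product: 28 bis-epoxide: (4R,5R)-trans-4,5-epoxide with C15 methyl on C4, (1R,2S)-1,2-epoxide, (6S)-lactone, (8S)-OTBDPS, 13-OTBDPS, via C5 mesylate 27 (not isolated)
Conditions: Ms2O, pyridine, CH2Cl2, 0 °C; then K2CO3, MeOH, 0 °C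
Reagents that add atoms: none
Why: Selective sulfonylation of the secondary C5 hydroxyl is followed by intramolecular Williamson-type SN2 closure by the tertiary C4 alkoxide with inversion at C5, which turns the (4R,5S)-diol into the trans-epoxide.

Step 22
Reactants: 28 bis-epoxide
Product: 29 bis-epoxide diol with free C8 and C13 hydroxyls
Conditions: Bu4NF, AcOH, THF, rt
Reagents that add atoms: none
Why: Acetic-acid-buffered fluoride removes both diphenylsilyl ethers under near-neutral conditions that the epoxides and the butenolide should tolerate.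

Step 23
Reactants: 29 bis-epoxide diol
Product: 30 C13 monoacetate with free (8S)-OH
Conditions: Ac2O (1.1 equiv), 2,4,6-collidine, CH2Cl2, −20 → 0 °C
Reagents that add atoms: acetic anhydride, CC(=O)OC(C)=O
Why: Acylation is much faster at the primary allylic C13 hydroxyl than at the hindered secondary C8 hydroxyl.

Step 24
Reactants: 31 2-(hydroxymethyl)prop-2-enoic acid
Product: 33 2-{[(tert-butyldimethylsilyl)oxy]methyl}prop-2-enoic acid, via bis-silyl derivative 32 (not isolated)
Conditions: TBSCl, imidazole, DMF, rt; then K2CO3, MeOH/H2O; citric acid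
Reagents that add atoms: tert-butyldimethylsilyl chloride, CC(C)(C)[Si](C)(C)Cl
Why: Silylation of both hydroxyl functions is followed by selective solvolysis of the labile silyl ester, which leaves the silyl ether.

Step 25
Reactants: 30 C13 monoacetate; 33 2-{[(tert-butyldimethylsilyl)oxy]methyl}prop-2-enoic acid
Product: 34 C8 ester of 30 with 33
Conditions: EDCI·HCl, DMAP, CH2Cl2, 0 °C → rt
Reagents that add atoms: none
Why: Carbodiimide (Steglich) esterification acylates the remaining secondary alcohol with retention at C8.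

Step 26
Reactants: 34 C8 ester
Product: 35 CNP0233746.1
Conditions: HF·pyridine, pyridine, THF, 0 °C
Reagents that add atoms: none
Why: Buffered fluoride cleaves the primary silyl ether without touching the esters, the epoxides or the butenolide.

**Compound list**

1 | furan-3-ylmethanol | OCc1ccoc1 | starting material
2 | tert-butyl(furan-3-ylmethoxy)dimethylsilane | CC(C)(C)[Si](C)(C)OCc1ccoc1 | intermediate
3 | 2-lithio derivative of 2 (not isolated) | [Li]c1occc1CO[Si](C)(C)C(C)(C)C | intermediate
4 | [2-(tert-butyldimethylsilyl)furan-3-yl]methanol | OCc1ccoc1[Si](C)(C)C(C)(C)C | intermediate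
5 | O,C-dilithio derivative of 4 (not isolated) | [Li]OCc1c([Li])coc1[Si](C)(C)C(C)(C)C | intermediate
6 | 5-(tert-butyldimethylsilyl)-4-(hydroxymethyl)furan-3-carbaldehyde | O=Cc1coc([Si](C)(C)C(C)(C)C)c1CO | intermediate
7 | 5-(tert-butyldimethylsilyl)-4-{[(tert-butyldiphenylsilyl)oxy]methyl}furan-3-carbaldehyde | O=Cc1coc([Si](C)(C)C(C)(C)C)c1CO[Si](c1ccccc1)(c1ccccc1)C(C)(C)C | intermediate
8 | 2,3-dibromoprop-1-ene | C=C(Br)CBr | starting material
9 | (2-bromoprop-2-en-1-yl)tributylstannane | C=C(Br)C[Sn](CCCC)(CCCC)CCCC | intermediate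
10 | (1S)-3-bromo-1-[5-(tert-butyldimethylsilyl)-4-{[(tert-butyldiphenylsilyl)oxy]methyl}furan-3-yl]but-3-en-1-ol | C=C(Br)C[C@H](O)c1coc([Si](C)(C)C(C)(C)C)c1CO[Si](c1ccccc1)(c1ccccc1)C(C)(C)C | intermediate
11 | C8 tert-butyldiphenylsilyl ether of 10, (8S) | C=C(Br)C[C@H](O[Si](c1ccccc1)(c1ccccc1)C(C)(C)C)c1coc([Si](C)(C)C(C)(C)C)c1CO[Si](c1ccccc1)(c1ccccc1)C(C)(C)C | intermediate
12 | 2-(tert-butyldimethylsilyloxy)furan formed from 11 (not isolated), (8S) | C=C(Br)C[C@H](O[Si](c1ccccc1)(c1ccccc1)C(C)(C)C)c1coc(O[Si](C)(C)C(C)(C)C)c1CO[Si](c1ccccc1)(c1ccccc1)C(C)(C)C | intermediate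
13 | 4-[(1S)-3-bromo-1-(tert-butyldiphenylsilyloxy)but-3-en-1-yl]-3-{[(tert-butyldiphenylsilyl)oxy]methyl}furan-2(5H)-one | C=C(Br)C[C@H](O[Si](c1ccccc1)(c1ccccc1)C(C)(C)C)C1=C(CO[Si](c2ccccc2)(c2ccccc2)C(C)(C)C)C(=O)OC1 | intermediate
14 | (S)-glycidol | OC[C@H]1CO1 | starting material
15 | (R)-2-{[(4-methoxybenzyl)oxy]methyl}oxirane | COc1ccc(COC[C@H]2CO2)cc1 | intermediate
16 | (2R)-1-[(4-methoxybenzyl)oxy]pent-4-yn-2-ol | COc1ccc(COC[C@H](O)CC#C)cc1 | intermediate
17 | enyne, (4R,8S): C5–OPMB, C4–OH, C1≡C2, C10=C14, C8–OTBDPS, butenolide with 13-OTBDPS | COc1ccc(COC[C@H](O)CC#CC(=C)C[C@H](O[Si](c2ccccc2)(c2ccccc2)C(C)(C)C)C2=C(CO[Si](c3ccccc3)(c3ccccc3)C(C)(C)C)C(=O)OC2)cc1 | intermediate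
18 | (1Z)-diene, (4R,8S) | COc1ccc(COC[C@H](O)C/C=C\C(=C)C[C@H](O[Si](c2ccccc2)(c2ccccc2)C(C)(C)C)C2=C(CO[Si](c3ccccc3)(c3ccccc3)C(C)(C)C)C(=O)OC2)cc1 | intermediate
19 | epoxy alcohol, (1R,2S,4R,8S) | COc1ccc(COC[C@H](O)C[C@@H]2O[C@@H]2C(=C)C[C@H](O[Si](c2ccccc2)(c2ccccc2)C(C)(C)C)C2=C(CO[Si](c3ccccc3)(c3ccccc3)C(C)(C)C)C(=O)OC2)cc1 | intermediate
20 | C4 triethylsilyl ether of 19, (1R,2S,4R,8S) | COc1ccc(COC[C@H](O[Si](CC)(CC)CC)C[C@@H]2O[C@@H]2C(=C)C[C@H](O[Si](c2ccccc2)(c2ccccc2)C(C)(C)C)C2=C(CO[Si](c3ccccc3)(c3ccccc3)C(C)(C)C)C(=O)OC2)cc1 | intermediate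
21 | C5 primary alcohol, (1R,2S,4R,8S) | OC[C@H](O[Si](CC)(CC)CC)C[C@@H]1O[C@@H]1C(=C)C[C@H](O[Si](c1ccccc1)(c1ccccc1)C(C)(C)C)C1=C(CO[Si](c2ccccc2)(c2ccccc2)C(C)(C)C)C(=O)OC1 | intermediate
22 | C5 aldehyde, (1R,2S,4R,8S) | O=C[C@H](O[Si](CC)(CC)CC)C[C@@H]1O[C@@H]1C(=C)C[C@H](O[Si](c1ccccc1)(c1ccccc1)C(C)(C)C)C1=C(CO[Si](c2ccccc2)(c2ccccc2)C(C)(C)C)C(=O)OC1 | intermediate
23 | key precursor, (4Z,1R,2S,8S): C5–OTBS/C4–OTES enediol ether and 2-(TBSO)furan | CC(C)(C)[Si](C)(C)O/C=C(\O[Si](CC)(CC)CC)C[C@@H]1O[C@@H]1C(=C)C[C@H](O[Si](c1ccccc1)(c1ccccc1)C(C)(C)C)c1coc(O[Si](C)(C)C(C)(C)C)c1CO[Si](c1ccccc1)(c1ccccc1)C(C)(C)C | intermediate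
24 | ten-membered keto butenolide, (1R,2S,5S,6S,8S): C4 ketone, 5-OTBS, 8-OTBDPS, 13-OTBDPS | CC(C)(C)[Si](c1ccccc1)(c1ccccc1)O[C@H]1CC(=C)[C@H]2O[C@H]2CC(=O)[C@@H](O[Si](C)(C)C(C)(C)C)[C@H]2OC(=O)C(CO[Si](c3ccccc3)(c3ccccc3)C(C)(C)C)=C12 | intermediate
25 | α-hydroxy ketone, (1R,2S,5S,6S,8S) | CC(C)(C)[Si](c1ccccc1)(c1ccccc1)O[C@H]1CC(=C)[C@H]2O[C@H]2CC(=O)[C@@H](O)[C@H]2OC(=O)C(CO[Si](c3ccccc3)(c3ccccc3)C(C)(C)C)=C12 | intermediate
26 | diol, (1R,2S,4R,5S,6S,8S) | CC(C)(C)[Si](c1ccccc1)(c1ccccc1)O[C@H]1CC(=C)[C@H]2O[C@H]2C[C@@](C)(O)[C@@H](O)[C@H]2OC(=O)C(CO[Si](c3ccccc3)(c3ccccc3)C(C)(C)C)=C12 | intermediate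
27 | C5 mesylate of 26 (not isolated) | CC(C)(C)[Si](c1ccccc1)(c1ccccc1)O[C@H]1CC(=C)[C@H]2O[C@H]2C[C@@](C)(O)[C@@H](OS(C)(=O)=O)[C@H]2OC(=O)C(CO[Si](c3ccccc3)(c3ccccc3)C(C)(C)C)=C12 | intermediate
28 | bis-epoxide, (1R,2S,4R,5R,6S,8S), 8-OTBDPS, 13-OTBDPS | CC(C)(C)[Si](c1ccccc1)(c1ccccc1)O[C@H]1CC(=C)[C@H]2O[C@H]2C[C@@]2(C)O[C@@H]2[C@H]2OC(=O)C(CO[Si](c3ccccc3)(c3ccccc3)C(C)(C)C)=C12 | intermediate
29 | bis-epoxide diol, 8-OH, 13-OH | O[C@H]1CC(=C)[C@H]2O[C@H]2C[C@@]2(C)O[C@@H]2[C@H]2OC(=O)C(CO)=C12 | intermediate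
30 | C13 monoacetate, 8-OH | O[C@H]1CC(=C)[C@H]2O[C@H]2C[C@@]2(C)O[C@@H]2[C@H]2OC(=O)C(COC(C)=O)=C12 | intermediate
31 | 2-(hydroxymethyl)prop-2-enoic acid | C=C(CO)C(=O)O | starting material
32 | tert-butyldimethylsilyl 2-{[(tert-butyldimethylsilyl)oxy]methyl}prop-2-enoate (not isolated) | C=C(CO[Si](C)(C)C(C)(C)C)C(=O)O[Si](C)(C)C(C)(C)C | intermediate
33 | 2-{[(tert-butyldimethylsilyl)oxy]methyl}prop-2-enoic acid | C=C(CO[Si](C)(C)C(C)(C)C)C(=O)O | intermediate
34 | C8 ester of 30 with 33 | C=C(CO[Si](C)(C)C(C)(C)C)C(=O)O[C@H]1CC(=C)[C@H]2O[C@H]2C[C@@]2(C)O[C@@H]2[C@H]2OC(=O)C(COC(C)=O)=C12 | intermediate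
35 | CNP0233746.1 | C=C(CO)C(=O)O[C@H]1CC(=C)[C@H]2O[C@H]2C[C@@]2(C)O[C@@H]2[C@H]2OC(=O)C(COC(C)=O)=C12 | target

**Step count and risks**

Total step count: 26. Longest linear sequence: 22 steps (1–4, 6–8, 11–23, 25, 26).

Steps most likely to fail:

1. Step 18 (anodic ring closure). The radical cation may be desilylated or captured by the medium, be oxidised further at C5, or couple between molecules before the ten-membered ring closes, and the two faces of the π-systems may not be differentiated. Fallback with known chemistry: it sets out from aldehyde 22 and uses a silylative intramolecular vinylogous Mukaiyama aldol reaction (TBSOTf, i-Pr2NEt, CH2Cl2, −78 °C, high dilution). The butenolide is converted in the flask into its 2-silyloxyfuran, which adds through C6 to the silyl-activated C5 aldehyde and should give the C5-silylated macrocyclic aldol F1. Selective removal of the triethylsilyl group (PPTS, MeOH, 0 °C) should give the C4 alcohol F2, and Dess–Martin oxidation of F2 comes back to the route at ketone 24.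

2. Step 20 (methyl addition). The ring conformation may override chelation, so that methyl is delivered to the other face of the C4 carbonyl. Fallback: it sets out from 25; the same addition would then give the 4-epi-diol F3. This is converted with 1,1′-thiocarbonyldiimidazole (DMAP, toluene, 80 °C) into the cyclic thiocarbonate F4. Corey–Winter olefination with 1,3-dimethyl-2-phenyl-1,3,2-diazaphospholidine (THF, 40 °C), a stereospecific syn-elimination, should give the (E)-C4=C5 alkene F5. Epoxidation of this trisubstituted alkene with dimethyldioxirane (acetone, 0 °C) from the outer face of the ring, the known preference of (E)-4,5-olefins in germacranolides, comes back to the route at bis-epoxide 28.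

3. Step 13 (directed epoxidation). Facial selectivity of oxygen delivery may be poor, and the vanadium catalyst may promote opening of the new vinyl epoxide by the C4 hydroxyl. Fallback: it sets out from diene 18, which is first silylated (TESCl, imidazole) to the dienyl triethylsilyl ether F6. Shi epoxidation with the D-glucose-derived N-aryl oxazolidinone ketone (Oxone, K2CO3, Bu4NHSO4, dimethoxymethane/buffer, −10 °C) is selective for cis-alkenes conjugated to a second π-system, and by analogy with (Z)-β-methylstyrene should give the (1R,2S)-epoxide under catalyst control. It comes back to the route at 20.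

**Further compounds**

F1 | step 18 | C5-silylated macrocyclic aldol, (1R,2S,4R,5S,6S,8S): 4-OTES, 5-OTBS, 8-OTBDPS, 13-OTBDPS | CC(C)(C)[Si](c1ccccc1)(c1ccccc1)O[C@H]1CC(=C)[C@H]2O[C@H]2C[C@@H](O[Si](CC)(CC)CC)[C@@H](O[Si](C)(C)C(C)(C)C)[C@H]2OC(=O)C(CO[Si](c3ccccc3)(c3ccccc3)C(C)(C)C)=C12
F2 | step 18 | C4 alcohol, (1R,2S,4R,5R,6S,8S): 4-OH, 5-OTBS | CC(C)(C)[Si](c1ccccc1)(c1ccccc1)O[C@H]1CC(=C)[C@H]2O[C@H]2C[C@@H](O)[C@@H](O[Si](C)(C)C(C)(C)C)[C@H]2OC(=O)C(CO[Si](c3ccccc3)(c3ccccc3)C(C)(C)C)=C12
F3 | step 20 | 4-epi-diol, (1R,2S,4S,5S,6S,8S) | CC(C)(C)[Si](c1ccccc1)(c1ccccc1)O[C@H]1CC(=C)[C@H]2O[C@H]2C[C@](C)(O)[C@@H](O)[C@H]2OC(=O)C(CO[Si](c3ccccc3)(c3ccccc3)C(C)(C)C)=C12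
F4 | step 20 | cyclic thiocarbonate of F3 across O4 and O5 | CC(C)(C)[Si](c1ccccc1)(c1ccccc1)O[C@H]1CC(=C)[C@H]2O[C@H]2C[C@]2(C)OC(=S)O[C@H]2[C@H]2OC(=O)C(CO[Si](c3ccccc3)(c3ccccc3)C(C)(C)C)=C12
F5 | step 20 | (4E)-alkene, (1R,2S,6R,8S): C4(CH3)=C5H in the ten-membered ring | CC(C)(C)[Si](c1ccccc1)(c1ccccc1)O[C@H]1CC(=C)[C@H]2O[C@H]2C/C(C)=C/[C@H]2OC(=O)C(CO[Si](c3ccccc3)(c3ccccc3)C(C)(C)C)=C12
F6 | step 13 | dienyl triethylsilyl ether, (1Z,4R,8S): C4 silyl ether of 18 | COc1ccc(COC[C@H](O[Si](CC)(CC)CC)C/C=C\C(=C)C[C@H](O[Si](c2ccccc2)(c2ccccc2)C(C)(C)C)C2=C(CO[Si](c3ccccc3)(c3ccccc3)C(C)(C)C)C(=O)OC2)cc1
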